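**Retrosynthetic overview**
- The acid is unveiled last from its methyl ester by a carboxylesterase; the maleimide C=C comes from selenoxide elimination on a 3-acylsuccinimide, whose C9–C3' bond is made by aldol addition of a succinimide dianion to a decalin C9 aldehyde, then oxidation.
- Succinimide fragment: side-chain stereocentre by Ir-catalysed asymmetric allylic alkylation of malonate; imide ring by alkylation/cyclisation and Krapcho reaction.
- Decalin: ring B is closed onto a ring-A enone by intramolecular aldol (C4a–C5; gives the tertiary OH and the cis fusion); C10 by enol-triflate carbonylation; C6 by equilibration.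
- Ring A: organocatalytic Michael addition/aldol condensation of propanal with a vinyl ketone (sets C2), copper-catalysed vinyl addition (C1, C9), Saegusa oxidation.
- The vinyl ketone comes from carboxylesterase desymmetrisation of dimethyl 3-methylglutarate (C8, first stereocentre). Ring order: imide ring (as a succinimide, separate fragment), ring A, ring B, then the maleimide double bond.

Assumption and convention: enzymes, ligands and standard reagents count as commercially available; decalin locants are those of the target (C1 bears acyl carbon C9, C2 methyl, C3=C4, C4a oxygen, C6 bears carboxyl carbon C10, C8 methyl, C8a; C3'/C4' = imide ring carbons), and "as in 37" means the same configuration as in the target.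

**Route**

Step 1
Reactants: 1 dimethyl 3-methylpentanedioate
Product: 2 (R)-5-methoxy-3-methyl-5-oxopentanoic acid
Conditions: pig liver esterase (a carboxylesterase), 0.2 M phosphate buffer pH 7.0/MeOH 4:1, −10 °C; acidify to pH 2, extract
Reagents that add atoms: water | O
Why: Enzymatic desymmetrisation by ester hydrolysis, in which the esterase distinguishes the two enantiotopic ester groups of the prochiral diester and so creates the C8 stereocentre.

Step 2
Reactants: 2 (R)-5-methoxy-3-methyl-5-oxopentanoic acid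
Product: 3 methyl (S)-5-chloro-3-methyl-5-oxopentanoate
Conditions: (COCl)2, DMF (cat.), CH2Cl2, 0 °C → rt
Reagents that add atoms: oxalyl chloride | O=C(Cl)C(=O)Cl
Why: Acid chloride formation through the chloroiminium (Vilsmeier-type) activator; the stereocentre is β to the carbonyl and cannot epimerise.

Step 3
Reactants: 3 methyl (S)-5-chloro-3-methyl-5-oxopentanoate
Product: 4 methyl (R)-3-methyl-5-oxohept-6-enoate
Conditions: CH2=CHSnBu3 (1.1 equiv), PdCl2(PPh3)2 (2 mol%), BHT (cat.), THF, 50 °C
Reagents that add atoms: tributyl(vinyl)stannane | C=C[Sn](CCCC)(CCCC)CCCC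
Why: Stille acyl cross-coupling (oxidative addition of the acid chloride, vinyl transfer from tin, reductive elimination) gives the vinyl ketone and leaves the methyl ester alone.

Step 4
Reactants: 4 methyl (R)-3-methyl-5-oxohept-6-enoate, 5 propanal
Product: 7 methyl (S)-3-[(R)-3-methyl-6-oxocyclohex-1-en-1-yl]butanoate, via keto aldehyde 6 (not isolated)
Conditions: (S)-2-[methoxy(diphenyl)methyl]pyrrolidine (10 mol%), ethyl 3,4-dihydroxybenzoate (20 mol%), 5 (3 equiv), neat, 4 °C; then TsOH·H2O (10 mol%), PhMe, 60 °C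
Reagents that add atoms: none
Why: Enamine-catalysed asymmetric Michael addition followed by acid-catalysed intramolecular aldol condensation (Robinson-type annulation), in which the prolinol ether shields one face of the propanal enamine so that C2 is set under catalyst control regardless of the remote C8 centre and only the six-membered closure is possible.

Step 5
Reactants: 7 methyl (S)-3-[(R)-3-methyl-6-oxocyclohex-1-en-1-yl]butanoate
Product: 9 methyl (3S)-3-[(1R,2S,3R)-2-ethenyl-3-methyl-6-oxocyclohexyl]butanoate, via C8a epimer 8 (not isolated)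
Conditions: CH2=CHMgBr (1.5 equiv), CuI (20 mol%), THF, −40 °C; MeOH quench; then NaOMe (0.2 equiv), MeOH, rt
Reagents that add atoms: vinylmagnesium bromide | C=C[Mg]Br
Why: Copper-catalysed conjugate addition delivers the vinyl group to C1 anti to the neighbouring C2 methyl, and methoxide equilibration of the α-carbon C8a then gives the all-equatorial (all-trans) ketone.

Step 6
Reactants: 9 methyl (3S)-3-[(1R,2S,3R)-2-ethenyl-3-methyl-6-oxocyclohexyl]butanoate
Product: 10 methyl (3S)-3-(2-formyl-3-methyl-6-oxocyclohexyl)butanoate (ring all-trans as in 9)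
Conditions: O3, CH2Cl2/MeOH 4:1, −78 °C; then Me2S, −78 °C → rt
Reagents that add atoms: ozone | [O-][O+]=O
Why: Ozonolysis with reductive work-up cleaves the only alkene to the C9 aldehyde, and because C1 is now α to that aldehyde its trans,trans arrangement is also the thermodynamic one.

Step 7
Reactants: 10 methyl (3S)-3-(2-formyl-3-methyl-6-oxocyclohexyl)butanoate
Product: 11 methyl (3S)-3-[2-(dimethoxymethyl)-3-methyl-6-oxocyclohexyl]butanoate (ring all-trans)
Conditions: HC(OMe)3, CeCl3·7H2O (10 mol%), MeOH, rt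
Reagents that add atoms: trimethyl orthoformate | COC(OC)OC
Why: Chemoselective acetalisation converts the unhindered aldehyde into its dimethyl acetal while the flanked ring ketone stays free.

Step 8
Reactants: 11 methyl (3S)-3-[2-(dimethoxymethyl)-3-methyl-6-oxocyclohexyl]butanoate
Product: 12 methyl (3S)-3-[2-(tert-butyldimethylsilyloxy)-6-(dimethoxymethyl)-5-methylcyclohex-2-en-1-yl]butanoate (C1 C2 C8a as in 9)
Conditions: LiN(iPr)2 (1.1 equiv), THF, −78 °C; then tBuMe2SiOTf, −78 → 0 °C
Reagents that add atoms: tert-butyldimethylsilyl triflate | CC(C)(C)[Si](C)(C)OS(=O)(=O)C(F)(F)F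
Why: Kinetic enolisation at the less hindered α'-CH2 (C4) and O-silylation give the regiodefined silyl enol ether, which also masks the ring ketone for the next two steps.

Step 9
Reactants: 12 silyl enol ether ester
Product: 13 (3S)-3-[2-(tert-butyldimethylsilyloxy)-6-(dimethoxymethyl)-5-methylcyclohex-2-en-1-yl]-N-methoxy-N-methylbutanamide
Conditions: MeNH(OMe)·HCl (1.5 equiv), iPrMgCl (3.0 equiv), THF, −20 → 0 °C
Reagents that add atoms: N,O-dimethylhydroxylamine hydrochloride | CNOC.Cl
Why: Weinreb amidation, in which the magnesium amide of N,O-dimethylhydroxylamine converts the methyl ester into the N-methoxy-N-methylamide.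

Step 10
Reactants: 13 Weinreb amide
Product: 14 (4S)-4-[2-(tert-butyldimethylsilyloxy)-6-(dimethoxymethyl)-5-methylcyclohex-2-en-1-yl]pentan-2-one
Conditions: MeMgBr (1.5 equiv), THF, 0 °C; pH 7 buffer work-up
Reagents that add atoms: methylmagnesium bromide | C[Mg]Br
Why: Weinreb ketone synthesis, in which the chelated tetrahedral intermediate stops at mono-addition and gives the methyl ketone on work-up.

Step 11
Reactants: 14 methyl ketone silyl enol ether
Product: 15 5-(dimethoxymethyl)-4-methyl-6-[(2S)-4-oxopentan-2-yl]cyclohex-2-en-1-one (4,5-trans and 5,6-trans)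
Conditions: Pd(OAc)2 (1.05 equiv), MeCN, rt
Reagents that add atoms: none
Why: Saegusa–Ito oxidation (palladation of the silyl enol ether and β-hydride elimination) installs the C3=C4 enone without touching a stereocentre.

Step 12
Reactants: 15 enone methyl ketone
Product: 17 1-(dimethoxymethyl)-2,8-dimethyl-4a-(triethylsilyloxy)-1,4a,5,7,8,8a-hexahydronaphthalen-6(2H)-one (target locants; cis-fused; C1 C2 C4a C8 C8a as in 37), via lithium aldolate 16 (not isolated)
Conditions: LiN(iPr)2 (1.05 equiv), THF, −78 °C, 1 h; then Et3SiOTf (1.1 equiv), −78 → −40 °C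
Reagents that add atoms: triethylsilyl triflate | CC[Si](CC)(CC)OS(=O)(=O)C(F)(F)F
Why: Intramolecular aldol addition (Robinson-type ketol closure) of the kinetic methyl-ketone enolate to the enone carbonyl through a chair with the C8 methyl equatorial and axial attack at C4a forms ring B cis-fused with the C4a oxygen cis to H-8a, and O-silylation of the aldolate blocks retro-aldol.

Step 13
Reactants: 17 silyl-protected cis-ketol
Product: 18 1-(dimethoxymethyl)-2,8-dimethyl-4a-(triethylsilyloxy)-1,2,4a,5,8,8a-hexahydronaphthalen-6-yl trifluoromethanesulfonate (target locants)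
Conditions: KN(SiMe3)2 (1.2 equiv), THF, −78 °C; then PhNTf2, −78 → 0 °C
Reagents that add atoms: N-phenylbis(trifluoromethanesulfonimide) | O=S(=O)(N(c1ccccc1)S(=O)(=O)C(F)(F)F)C(F)(F)F
Why: Enol triflate formation by kinetic deprotonation at C7, away from the neopentyl C5, and O-sulfonylation, with any minor C5=C6 isomer removed by chromatography.

Step 14
Reactants: 18 enol triflate
Product: 19 methyl 1-(dimethoxymethyl)-2,8-dimethyl-4a-(triethylsilyloxy)-1,2,4a,5,8,8a-hexahydronaphthalene-6-carboxylate (target locants)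
Conditions: CO (1 atm), MeOH, Et3N, Pd(OAc)2 (5 mol%), Ph2P(CH2)3PPh2 (5 mol%), DMF, 60 °C
Reagents that add atoms: carbon monoxide | [C-]#[O+]; methanol | CO
Why: Palladium-catalysed alkoxycarbonylation of the vinyl triflate (oxidative addition, CO insertion, methanolysis) introduces C10 as the methyl ester.

Step 15
Reactants: 19 unsaturated ester
Product: 21 methyl 1-(dimethoxymethyl)-2,8-dimethyl-4a-(triethylsilyloxy)-1,2,4a,5,6,7,8,8a-octahydronaphthalene-6-carboxylate (target locants; all six centres as in 37), via C6 epimer 20 (not isolated)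
Conditions: Mg turnings (10 equiv), MeOH, 0 °C → rt; then NaOMe (0.3 equiv), MeOH, 40 °C
Reagents that add atoms: none
Why: Dissolving-metal conjugate reduction of the enoate followed by methoxide equilibration sets C6 under thermodynamic control, the ester going equatorial, cis to the C8 methyl and away from the axial C4a silyloxy group.

Step 16
Reactants: 21 saturated ester acetal
Product: 22 methyl 1-formyl-2,8-dimethyl-4a-(triethylsilyloxy)-1,2,4a,5,6,7,8,8a-octahydronaphthalene-6-carboxylate (target locants; centres as in 37)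
Conditions: LiBF4 (1 equiv), MeCN/H2O 98:2, rt → 40 °C
Reagents that add atoms: water | O
Why: Mild Lewis-acid acetal hydrolysis unmasks the C9 aldehyde while the tertiary silyl ether and the ester survive, C1 already being in its thermodynamic configuration.

Step 17
Reactants: 23 (E)-oct-2-en-1-ol
Product: 24 methyl (E)-oct-2-en-1-yl carbonate
Conditions: ClCO2Me, pyridine, CH2Cl2, 0 °C
Reagents that add atoms: methyl chloroformate | COC(=O)Cl
Why: O-Acylation of the allylic alcohol gives the carbonate leaving group for allylic substitution.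

Step 18
Reactants: 24 methyl (E)-oct-2-en-1-yl carbonate, 25 dimethyl propanedioate
Product: 26 dimethyl 2-[(3S)-oct-1-en-3-yl]propanedioate
Conditions: [Ir(cod)Cl]2 (2 mol%), (Ra,R,R)-(1,1'-binaphthalene-2,2'-diyl) N,N-bis(1-phenylethyl)phosphoramidite (4 mol%), 1,5,7-triazabicyclo[4.4.0]dec-5-ene (8 mol%), THF, rt
Reagents that add atoms: none
Why: Iridium-catalysed asymmetric allylic alkylation, in which the malonate attacks the substituted terminus of the iridium allyl intermediate to give the branched product and the ligand enantiomer is the one that gives the (S) side-chain stereocentre.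

Step 19
Reactants: 26 dimethyl 2-[(3S)-oct-1-en-3-yl]propanedioate, 27 2-bromoacetamide
Product: 29 methyl 3-[(3S)-oct-1-en-3-yl]-2,5-dioxopyrrolidine-3-carboxylate (C3 epimers), via amide diester 28 (not isolated)
Conditions: NaH (1.05 equiv), DMF, 0 °C; 27; then NaH (1.1 equiv), 0 → 40 °C; aqueous work-up
Reagents that add atoms: none
Why: Malonate SN2 alkylation followed by base-induced 5-exo-trig N-acylation closes the imide ring, the side-chain centre having no acidic proton and the new quaternary carbon being an inconsequential epimer mixture.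

Step 20
Reactants: 29 imide ester
Product: 30 3-[(3S)-oct-1-en-3-yl]pyrrolidine-2,5-dione (C3 epimers)
Conditions: LiCl (3 equiv), H2O (2 equiv), DMSO, 140 °C
Reagents that add atoms: none
Why: Krapcho dealkoxycarbonylation removes the extra ester and leaves a C3 epimer mixture that is erased when this carbon becomes sp2.

Step 21
Reactants: 30 3-[(3S)-oct-1-en-3-yl]pyrrolidine-2,5-dione, 22 decalin aldehyde
Product: 31 aldol adduct: methyl 1-{hydroxy[4-((3S)-oct-1-en-3-yl)-2,5-dioxopyrrolidin-3-yl]methyl}-2,8-dimethyl-4a-(triethylsilyloxy)octahydronaphthalene-6-carboxylate (mixture at C9 C3' C4')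
Conditions: 30 (1.2 equiv), LiN(iPr)2 (2.5 equiv), THF, −78 → −20 °C; then 22, −78 °C; H2O quench
Reagents that add atoms: none
Why: Aldol addition of the imide N,C-dianion (second deprotonation at the unsubstituted ring CH2) to the aldehyde forms the C9–C3' bond, and the three new centres are erased in steps 22 to 24.

Step 22
Reactants: 31 aldol adduct
Product: 32 3-acylsuccinimide: methyl 1-[4-((3S)-oct-1-en-3-yl)-2,5-dioxopyrrolidine-3-carbonyl]-2,8-dimethyl-4a-(triethylsilyloxy)octahydronaphthalene-6-carboxylate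
Conditions: Dess–Martin periodinane, CH2Cl2, 0 °C → rt
Reagents that add atoms: none
Why: Dess–Martin oxidation converts the secondary alcohol into the C9 ketone and gives the enolisable β-dicarbonyl.

Step 23
Reactants: 32 3-acylsuccinimide
Product: 33 3-(phenylselanyl) derivative of 32 (selenium on the carbon between the two carbonyls)
Conditions: PhSeCl (1.1 equiv), pyridine (1.2 equiv), CH2Cl2, 0 °C
Reagents that add atoms: benzeneselenenyl chloride | Cl[Se]c1ccccc1
Why: Electrophilic α-selenenylation of the enolised β-dicarbonyl at its only α-carbon, selenium entering anti to the neighbouring side chain and therefore syn to the ring hydrogen needed next.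

Step 24
Reactants: 33 selenide
Product: 35 methyl ester triethylsilyl ether of 37 (maleimide), via selenoxide 34 (not isolated)
Conditions: mCPBA (1.05 equiv), CH2Cl2, −78 → 0 °C
Reagents that add atoms: none
Why: Selenide oxidation and selenoxide syn-elimination with the adjacent ring hydrogen give the tetrasubstituted maleimide alkene without base, so the now vinylogously acidic side-chain centre is not epimerised.

Step 25
Reactants: 35 silyl-protected maleimide methyl ester
Product: 36 methyl ester of 37
Conditions: HF·pyridine, pyridine, THF, 0 °C → rt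
Reagents that add atoms: none
Why: Buffered fluoride desilylation frees the tertiary allylic alcohol without acid-induced ionisation.

Step 26
Reactants: 36 methyl ester of 37
Product: 37 (2R,4S,4aR,5S,6R,8aR)-5-{2,5-dioxo-4-[(3S)-oct-1-en-3-yl]-2,5-dihydro-1H-pyrrole-3-carbonyl}-8a-hydroxy-4,6-dimethyl-1,2,3,4,4a,5,6,8a-octahydronaphthalene-2-carboxylic acid
Conditions: pig liver esterase (a carboxylesterase), 0.1 M phosphate buffer pH 7.0/DMSO 9:1, 25 °C; then pH 3, EtOAc
Reagents that add atoms: water | O
Why: Enzymatic ester hydrolysis at pH 7 liberates the carboxylic acid without the base that would epimerise the side chain or open the imide.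

**Compound list**
1 | dimethyl 3-methylpentanedioate | COC(=O)CC(C)CC(=O)OC | starting material
2 | (R)-5-methoxy-3-methyl-5-oxopentanoic acid | OC(=O)C[C@@H](C)CC(=O)OC | intermediate
3 | methyl (S)-5-chloro-3-methyl-5-oxopentanoate | ClC(=O)C[C@@H](C)CC(=O)OC | intermediate
4 | methyl (R)-3-methyl-5-oxohept-6-enoate | C=CC(=O)C[C@@H](C)CC(=O)OC | intermediate
5 | propanal | CCC=O | starting material
6 | methyl (3R,8R)-3,8-dimethyl-5,9-dioxononanoate | COC(=O)C[C@H](C)CC(=O)CC[C@@H](C)C=O | intermediate
7 | methyl (S)-3-[(R)-3-methyl-6-oxocyclohex-1-en-1-yl]butanoate | COC(=O)C[C@H](C)C1=C[C@H](C)CCC1=O | intermediate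
8 | methyl (3S)-3-[(1S,2S,3R)-2-ethenyl-3-methyl-6-oxocyclohexyl]butanoate (C8a epimer of 9) | COC(=O)C[C@H](C)[C@H]1[C@@H](C=C)[C@H](C)CCC1=O | intermediate
9 | methyl (3S)-3-[(1R,2S,3R)-2-ethenyl-3-methyl-6-oxocyclohexyl]butanoate (ring all-trans) | COC(=O)C[C@H](C)[C@@H]1[C@@H](C=C)[C@H](C)CCC1=O | intermediate
10 | methyl (3S)-3-(2-formyl-3-methyl-6-oxocyclohexyl)butanoate (ring all-trans) | COC(=O)C[C@H](C)[C@@H]1[C@@H](C=O)[C@H](C)CCC1=O | intermediate
11 | methyl (3S)-3-[2-(dimethoxymethyl)-3-methyl-6-oxocyclohexyl]butanoate (ring all-trans) | COC(=O)C[C@H](C)[C@@H]1[C@@H](C(OC)OC)[C@H](C)CCC1=O | intermediate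
12 | methyl (3S)-3-[2-(tert-butyldimethylsilyloxy)-6-(dimethoxymethyl)-5-methylcyclohex-2-en-1-yl]butanoate | COC(=O)C[C@H](C)[C@@H]1[C@@H](C(OC)OC)[C@H](C)CC=C1O[Si](C)(C)C(C)(C)C | intermediate
13 | N-methoxy-N-methyl amide corresponding to ester 12 | CON(C)C(=O)C[C@H](C)[C@@H]1[C@@H](C(OC)OC)[C@H](C)CC=C1O[Si](C)(C)C(C)(C)C | intermediate
14 | (4S)-4-[2-(tert-butyldimethylsilyloxy)-6-(dimethoxymethyl)-5-methylcyclohex-2-en-1-yl]pentan-2-one | CC(=O)C[C@H](C)[C@@H]1[C@@H](C(OC)OC)[C@H](C)CC=C1O[Si](C)(C)C(C)(C)C | intermediate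
15 | 5-(dimethoxymethyl)-4-methyl-6-[(2S)-4-oxopentan-2-yl]cyclohex-2-en-1-one (4,5-trans; 5,6-trans) | CC(=O)C[C@H](C)[C@@H]1[C@@H](C(OC)OC)[C@H](C)C=CC1=O | intermediate
16 | lithium alkoxide of the cis-fused ketol (C4a–O−; ketone at C6) | COC(OC)[C@@H]1[C@H]2[C@@H](C)CC(=O)C[C@@]2([O-])C=C[C@H]1C.[Li+] | intermediate
17 | 1-(dimethoxymethyl)-2,8-dimethyl-4a-(triethylsilyloxy)-1,4a,5,7,8,8a-hexahydronaphthalen-6(2H)-one (target locants; cis-fused) | COC(OC)[C@@H]1[C@H]2[C@@H](C)CC(=O)C[C@@]2(O[Si](CC)(CC)CC)C=C[C@H]1C | intermediate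
18 | C6=C7 enol triflate of 17 | COC(OC)[C@@H]1[C@H]2[C@@H](C)C=C(OS(=O)(=O)C(F)(F)F)C[C@@]2(O[Si](CC)(CC)CC)C=C[C@H]1C | intermediate
19 | C6=C7 unsaturated methyl ester (C10 installed) | COC(OC)[C@@H]1[C@H]2[C@@H](C)C=C(C(=O)OC)C[C@@]2(O[Si](CC)(CC)CC)C=C[C@H]1C | intermediate
20 | C6 epimer of 21 (axial ester, cis to the C4a oxygen) | COC(OC)[C@@H]1[C@H]2[C@@H](C)C[C@H](C(=O)OC)C[C@@]2(O[Si](CC)(CC)CC)C=C[C@H]1C | intermediate
21 | methyl 1-(dimethoxymethyl)-2,8-dimethyl-4a-(triethylsilyloxy)-1,2,4a,5,6,7,8,8a-octahydronaphthalene-6-carboxylate (target locants; centres as in 37) | COC(OC)[C@@H]1[C@H]2[C@@H](C)C[C@@H](C(=O)OC)C[C@@]2(O[Si](CC)(CC)CC)C=C[C@H]1C | intermediate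
22 | methyl 1-formyl-2,8-dimethyl-4a-(triethylsilyloxy)-1,2,4a,5,6,7,8,8a-octahydronaphthalene-6-carboxylate (target locants; centres as in 37) | O=C[C@@H]1[C@H]2[C@@H](C)C[C@@H](C(=O)OC)C[C@@]2(O[Si](CC)(CC)CC)C=C[C@H]1C | intermediate
23 | (E)-oct-2-en-1-ol | CCCCC/C=C/CO | starting material
24 | methyl (E)-oct-2-en-1-yl carbonate | CCCCC/C=C/COC(=O)OC | intermediate
25 | dimethyl propanedioate | COC(=O)CC(=O)OC | starting material
26 | dimethyl 2-[(3S)-oct-1-en-3-yl]propanedioate | C=C[C@H](CCCCC)C(C(=O)OC)C(=O)OC | intermediate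
27 | 2-bromoacetamide | NC(=O)CBr | starting material
28 | dimethyl 2-(2-amino-2-oxoethyl)-2-[(3S)-oct-1-en-3-yl]propanedioate | C=C[C@H](CCCCC)C(CC(N)=O)(C(=O)OC)C(=O)OC | intermediate
29 | methyl 3-[(3S)-oct-1-en-3-yl]-2,5-dioxopyrrolidine-3-carboxylate (C3 epimers) | C=C[C@H](CCCCC)C1(C(=O)OC)CC(=O)NC1=O | intermediate
30 | 3-[(3S)-oct-1-en-3-yl]pyrrolidine-2,5-dione (C3 epimers) | C=C[C@H](CCCCC)C1CC(=O)NC1=O | intermediate
31 | aldol adduct of 30 and 22 (mixture at C9, C3', C4') | C=C[C@H](CCCCC)C1C(C(O)[C@@H]2[C@H]3[C@@H](C)C[C@@H](C(=O)OC)C[C@@]3(O[Si](CC)(CC)CC)C=C[C@H]2C)C(=O)NC1=O | intermediate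
32 | 3-acylsuccinimide (C9 ketone; mixture at C3', C4') | C=C[C@H](CCCCC)C1C(C(=O)[C@@H]2[C@H]3[C@@H](C)C[C@@H](C(=O)OC)C[C@@]3(O[Si](CC)(CC)CC)C=C[C@H]2C)C(=O)NC1=O | intermediate
33 | 3-(phenylselanyl)-3-acylsuccinimide | C=C[C@H](CCCCC)C1C(C(=O)[C@@H]2[C@H]3[C@@H](C)C[C@@H](C(=O)OC)C[C@@]3(O[Si](CC)(CC)CC)C=C[C@H]2C)([Se]c2ccccc2)C(=O)NC1=O | intermediate
34 | selenoxide of 33 | C=C[C@H](CCCCC)C1C(C(=O)[C@@H]2[C@H]3[C@@H](C)C[C@@H](C(=O)OC)C[C@@]3(O[Si](CC)(CC)CC)C=C[C@H]2C)([Se](=O)c2ccccc2)C(=O)NC1=O | intermediate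
35 | methyl ester, C4a triethylsilyl ether of 37 | C=C[C@H](CCCCC)C1=C(C(=O)[C@@H]2[C@H]3[C@@H](C)C[C@@H](C(=O)OC)C[C@@]3(O[Si](CC)(CC)CC)C=C[C@H]2C)C(=O)NC1=O | intermediate
36 | methyl ester of 37 | C=C[C@H](CCCCC)C1=C(C(=O)[C@@H]2[C@H]3[C@@H](C)C[C@@H](C(=O)OC)C[C@@]3(O)C=C[C@H]2C)C(=O)NC1=O | intermediate
37 | (2R,4S,4aR,5S,6R,8aR)-5-{2,5-dioxo-4-[(3S)-oct-1-en-3-yl]-2,5-dihydro-1H-pyrrole-3-carbonyl}-8a-hydroxy-4,6-dimethyl-1,2,3,4,4a,5,6,8a-octahydronaphthalene-2-carboxylic acid (CNP0326775.3) | C=C[C@H](CCCCC)C1=C(C(=O)[C@@H]2[C@H]3[C@@H](C)C[C@@H](C(=O)O)C[C@@]3(O)C=C[C@H]2C)C(=O)NC1=O | target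

**Totals and weak points**

Total step count: 26. Longest linear sequence: 22 steps (steps 1–16, then 21–26).

The three steps most likely to fail:

Step 12 (aldol ring closure; risks are the wrong enolate, retro-aldol or poor cis selectivity). The fallback sets out from 13 and comes back at 17. ClCH2Li (made from ICH2Cl and MeLi·LiBr, THF, −78 °C) converts the Weinreb amide into the chloromethyl ketone F1. Pd(OAc)2 in MeCN then gives the enone chloromethyl ketone F2. SmI2 (2.2 equiv, THF, −78 °C) reduces the C–Cl bond to a regiodefined samarium enolate, which closes ring B in a samarium Reformatsky-type aldol to the free cis-ketol F3. Et3SiOTf with 2,6-di-tert-butylpyridine (CH2Cl2, −78 °C) silylates F3 to 17.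

Step 21 (dianion aldol with a hindered, enolisable aldehyde). The fallback sets out from 22 and comes back at 32. Pinnick oxidation (NaClO2, NaH2PO4, 2-methylbut-2-ene, tBuOH/H2O) gives the C9 carboxylic acid F4, and 1,1'-carbonyldiimidazole in THF gives the acyl imidazole F5. Claisen-type C-acylation of the dianion of 30 (2.2 equiv, THF, −78 → −20 °C) with F5 gives 32 directly, so that 31 and step 22 are bypassed.

Step 26 (the esterase may not accept the bulky, electrophilic substrate). The fallback sets out from 36 and comes back at 37. Me3SnOH (ClCH2CH2Cl, 60 °C) transfers hydroxide to the methyl ester under neutral, non-enzymatic conditions to give the trimethylstannyl ester F6, which dilute HCl work-up converts into 37.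

Further compounds
F1 | step 12 | chloromethyl ketone (ClCH2C(=O) analogue of 14) | ClCC(=O)C[C@H](C)[C@@H]1[C@@H](C(OC)OC)[C@H](C)CC=C1O[Si](C)(C)C(C)(C)C
F2 | step 12 | enone chloromethyl ketone (ClCH2C(=O) analogue of 15) | ClCC(=O)C[C@H](C)[C@@H]1[C@@H](C(OC)OC)[C@H](C)C=CC1=O
F3 | step 12 | free cis-ketol (17 without the silyl group) | COC(OC)[C@@H]1[C@H]2[C@@H](C)CC(=O)C[C@@]2(O)C=C[C@H]1C
F4 | step 21 | C9 carboxylic acid from 22 | OC(=O)[C@@H]1[C@H]2[C@@H](C)C[C@@H](C(=O)OC)C[C@@]2(O[Si](CC)(CC)CC)C=C[C@H]1C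
F5 | step 21 | C9 acyl imidazole | O=C(n1ccnc1)[C@@H]1[C@H]2[C@@H](C)C[C@@H](C(=O)OC)C[C@@]2(O[Si](CC)(CC)CC)C=C[C@H]1C
F6 | step 26 | trimethylstannyl ester of 37 | C=C[C@H](CCCCC)C1=C(C(=O)[C@@H]2[C@H]3[C@@H](C)C[C@@H](C(=O)O[Sn](C)(C)C)C[C@@]3(O)C=C[C@H]2C)C(=O)NC1=O
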